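**Retrosynthetic overview**

1. The target comes from its 4-O-diethylcarbamate by reductive deprotection. The carbamate comes from an acyclic (8R,8'S)-8,8'-dimethyl-dibenzylbutane (guaiacyl OH free, syringyl OH as carbamate) by dehydrogenative closure of the C7'–C2 bond: DDQ makes a p-quinone methide at C7', and the syringyl ring closes the carbocycle and sets C7'.
2. Enabling feature: the free 4'-OH lies para to C7' on the pendant ring (a latent quinone methide), and the ring to be fused is a 3,5-dimethoxy-4-oxy arene whose C2 and C6 are equivalent, each ortho to one OMe and para to the other, so closure has only one site.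
3. The dibenzylbutane comes from two aryl bromides and meso-2,3-dimethylsuccinic anhydride. C7 and C7' are the two anhydride carbonyls, each arylated (Rh-catalysed enantioselective desymmetrization, then Weinreb ketone synthesis) and each hydrogenolysed to CH2.
4. The cis relationship of C8/C8' comes from syn-hydrogenation of 2,3-dimethylmaleic anhydride; the absolute configuration comes from the desymmetrization.
5. Ring order: both benzene rings are bought, the anhydride ring is opened in step 3, and the carbocycle C7'–C2–C1–C7–C8–C8' of the tetralin is the only ring built, last.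

Key step: step 8

Assumption: the sense of induction in the anhydride desymmetrization follows the ligand enantiomer; (S)-t-Bu-PHOX is written, and its antipode is to be used if a trial run arylates the other carbonyl group.

**Step 1**
Reactants: 1 2,3-dimethylmaleic anhydride
Product: 2 meso-2,3-dimethylsuccinic anhydride [(3R,4S)-3,4-dimethyloxolane-2,5-dione]
Conditions: H2 (4 bar), 10% Pd/C, EtOAc, rt
Reagents that add atoms: none
Why: Heterogeneous catalytic hydrogenation delivers both hydrogens to one face of the tetrasubstituted C=C (syn addition), so the two new stereocentres (the future C8 and C8') are set cis to each other and the product is the achiral meso anhydride.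

**Step 2**
Reactants: 3 4-bromo-2,6-dimethoxyphenol
Product: 4 4-bromo-2,6-dimethoxyphenyl N,N-diethylcarbamate
Conditions: Et2NCOCl, K2CO3, MeCN, reflux
Reagents that add atoms: N,N-diethylcarbamoyl chloride CCN(CC)C(Cl)=O
Why: O-Carbamoylation of a phenoxide; the diethylcarbamate should survive aryllithium formation at −78 °C, hydrogenolysis and DDQ/TFA, and as an O-acyl group it later blocks quinone methide formation on this ring.

**Step 3**
Reactants: 2 meso-2,3-dimethylsuccinic anhydride; 4 4-bromo-2,6-dimethoxyphenyl N,N-diethylcarbamate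
Product: 7 (2R,3S)-4-[4-(diethylcarbamoyloxy)-3,5-dimethoxyphenyl]-2,3-dimethyl-4-oxobutanoic acid, via aryllithium 5 (not isolated), via arylzinc triflate 6 (not isolated)
Conditions: 4, n-BuLi, THF, −78 °C; Zn(OTf)2, −78 °C → rt; then 2, [Rh(cod)Cl]2 (cat.), (S)-t-Bu-PHOX (cat.), THF, 50 °C; 1 M HCl
Reagents that add atoms: none
Why: Rh-catalysed enantioselective desymmetrization of a meso succinic anhydride with an arylzinc reagent made in situ (acyl C–O oxidative addition, transmetalation, reductive elimination), a reaction type with close precedent on cis-2,3-dimethylsuccinic anhydride; no stereocentre is made, the chiral ligand selects the carbonyl bound to the (S)-configured ring carbon and so fixes the absolute configuration (ketone next to the future C8, acid next to the future C8').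

**Step 4**
Reactants: 7 (2R,3S)-4-[4-(diethylcarbamoyloxy)-3,5-dimethoxyphenyl]-2,3-dimethyl-4-oxobutanoic acid
Product: 8 (2R,3R)-4-[4-(diethylcarbamoyloxy)-3,5-dimethoxyphenyl]-2,3-dimethylbutanoic acid
Conditions: H2 (4 bar), 10% Pd/C, AcOH, HClO4 (cat.), 50 °C
Reagents that add atoms: none
Why: Catalytic hydrogenation of the aryl ketone and hydrogenolysis of the resulting benzylic C–O bond (as the carbinol or as the γ-lactone it forms, a secondary benzylic ester), the classical conversion of 4-aryl-4-oxobutanoic acids into 4-arylbutanoic acids, which runs on the metal surface and should leave C8, C8' and the carbamate untouched.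

**Step 5**
Reactants: 8 (2R,3R)-4-[4-(diethylcarbamoyloxy)-3,5-dimethoxyphenyl]-2,3-dimethylbutanoic acid
Product: 10 4-[(2R,3R)-4-[methoxy(methyl)amino]-2,3-dimethyl-4-oxobutyl]-2,6-dimethoxyphenyl N,N-diethylcarbamate, via acyl imidazole 9 (not isolated)
Conditions: CDI, CH2Cl2, rt; then MeNH(OMe)·HCl, rt
Reagents that add atoms: N,O-dimethylhydroxylamine hydrochloride CNOC.Cl
Why: Weinreb amide formation through the acyl imidazole, a mild activation without acid chloride or strong base, so the α-stereocentre (C8') should be retained.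

**Step 6**
Reactants: 10 4-[(2R,3R)-4-[methoxy(methyl)amino]-2,3-dimethyl-4-oxobutyl]-2,6-dimethoxyphenyl N,N-diethylcarbamate; 11 1-(benzyloxy)-4-bromo-2-methoxybenzene
Product: 13 4-[(2R,3R)-4-[4-(benzyloxy)-3-methoxyphenyl]-2,3-dimethyl-4-oxobutyl]-2,6-dimethoxyphenyl N,N-diethylcarbamate, via aryllithium 12 (not isolated)
Conditions: 11, n-BuLi, THF, −78 °C; then 10, −78 → −40 °C; 1 M HCl
Reagents that add atoms: none
Why: Weinreb ketone synthesis: the aryllithium from bromine–lithium exchange adds once because the chelated tetrahedral adduct persists until the acidic work-up, and at −78 °C addition should be faster than α-deprotonation or attack on the hindered diethylcarbamate.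

**Step 7**
Reactants: 13 4-[(2R,3R)-4-[4-(benzyloxy)-3-methoxyphenyl]-2,3-dimethyl-4-oxobutyl]-2,6-dimethoxyphenyl N,N-diethylcarbamate
Product: 14 4-[(2R,3S)-4-(4-hydroxy-3-methoxyphenyl)-2,3-dimethylbutyl]-2,6-dimethoxyphenyl N,N-diethylcarbamate
Conditions: H2 (4 bar), 10% Pd/C, AcOH, 40 °C
Reagents that add atoms: none
Why: One hydrogenolysis over Pd/C removes the O-benzyl group and reduces the para-oxygenated aryl ketone through the carbinol to CH2 (benzylic deoxygenation), unmasking the free 4'-OH needed in the key step while C8 and C8' stay untouched (only the CIP descriptor of C8' changes).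

**Step 8**
Reactants: 14 4-[(2R,3S)-4-(4-hydroxy-3-methoxyphenyl)-2,3-dimethylbutyl]-2,6-dimethoxyphenyl N,N-diethylcarbamate
Product: 16 (6R,7R,8R)-8-(4-hydroxy-3-methoxyphenyl)-1,3-dimethoxy-6,7-dimethyl-5,6,7,8-tetrahydronaphthalen-2-yl N,N-diethylcarbamate, via quinone methide 15 (not isolated)
Conditions: DDQ (1.0 equiv, slow addition), CH2Cl2/TFA (10:1), 0 °C
Reagents that add atoms: none
Why: DDQ removes hydride from C7' of the only ring with a free para-OH (the carbamate ring cannot form a quinone methide and a cation at C7 would have no para donor), giving p-quinone methide 15, which TFA protonates to the 4-hydroxybenzyl cation. C2 of the 3,5-dimethoxyaryl carbamate ring attacks C7' in a Friedel–Crafts alkylation, a 6-exo-trig closure onto the exocyclic C7'=C1' bond (6-endo with respect to the arene), and rearomatization completes the C7'–C2 bond and the carbocycle in one operation from a C–H bond. The closest known reaction types are the DDQ/TFA oxidative cyclization of dibenzylbutane-type lignans to 1-aryltetralins and the acid cyclization of 7'-hydroxy lignans, which pass through the same cation. C7' is the only new stereocentre and is set by the substrate: the methoxy group at C3 (peri to C7') forces the incoming aryl pseudo-axial, the 8'-methyl then lies anti to it with the 8-methyl equatorial, whereas the C7' epimer would need a 1,3-diaxial aryl/8-methyl contact, so the 7',8'-trans (7'R) product should form. Regioselectivity needs no control because C2 and C6 of the nucleophilic ring are equivalent and each is ortho to one OMe and para to the other. The selectivity risks are over-oxidation of 16 and loss of C8' by tautomerization of 15 to the styrene; they are countered by one equivalent of DDQ added slowly at 0 °C, by having acid present so that the cation is trapped intramolecularly at once, and by the peri strain that keeps the pendant ring of 16 out of the plane a second hydride loss would need.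

**Step 9**
Reactants: 16 (6R,7R,8R)-8-(4-hydroxy-3-methoxyphenyl)-1,3-dimethoxy-6,7-dimethyl-5,6,7,8-tetrahydronaphthalen-2-yl N,N-diethylcarbamate
Product: 17 (6R,7R,8R)-8-(4-hydroxy-3-methoxyphenyl)-1,3-dimethoxy-6,7-dimethyl-5,6,7,8-tetrahydronaphthalen-2-ol [(−)-(7'R,8R,8'R)-4,4'-dihydroxy-3,3',5-trimethoxy-2,7'-cyclolignan]
Conditions: LiAlH4, THF, 65 °C; aq. Rochelle salt, under argon
Reagents that add atoms: none
Why: Reductive cleavage of an aryl carbamate: hydride adds to the carbamate carbonyl and the hindered aryloxide is expelled (the formamide left is reduced to the tertiary amine), conditions under which the tetralin, the methyl ethers and the three stereocentres should be inert.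

**Compound list**

1 | 2,3-dimethylmaleic anhydride | CC1=C(C)C(=O)OC1=O | starting material
2 | meso-2,3-dimethylsuccinic anhydride, (3R,4S)-3,4-dimethyloxolane-2,5-dione | C[C@@H]1[C@H](C)C(=O)OC1=O | intermediate
3 | 4-bromo-2,6-dimethoxyphenol | COc1cc(Br)cc(OC)c1O | starting material
4 | 4-bromo-2,6-dimethoxyphenyl N,N-diethylcarbamate | CCN(CC)C(=O)Oc1c(OC)cc(Br)cc1OC | intermediate
5 | [4-(diethylcarbamoyloxy)-3,5-dimethoxyphenyl]lithium (formed in the flask) | CCN(CC)C(=O)Oc1c(OC)cc([Li])cc1OC | intermediate
6 | [4-(diethylcarbamoyloxy)-3,5-dimethoxyphenyl]zinc trifluoromethanesulfonate (formed in the flask) | CCN(CC)C(=O)Oc1c(OC)cc([Zn]OS(=O)(=O)C(F)(F)F)cc1OC | intermediate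
7 | (2R,3S)-4-[4-(diethylcarbamoyloxy)-3,5-dimethoxyphenyl]-2,3-dimethyl-4-oxobutanoic acid | OC(=O)[C@H](C)[C@H](C)C(=O)c1cc(OC)c(OC(=O)N(CC)CC)c(OC)c1 | intermediate
8 | (2R,3R)-4-[4-(diethylcarbamoyloxy)-3,5-dimethoxyphenyl]-2,3-dimethylbutanoic acid | OC(=O)[C@H](C)[C@H](C)Cc1cc(OC)c(OC(=O)N(CC)CC)c(OC)c1 | intermediate
9 | 4-[(2R,3R)-4-(imidazol-1-yl)-2,3-dimethyl-4-oxobutyl]-2,6-dimethoxyphenyl N,N-diethylcarbamate (formed in the flask) | O=C([C@H](C)[C@H](C)Cc1cc(OC)c(OC(=O)N(CC)CC)c(OC)c1)n1ccnc1 | intermediate
10 | 4-[(2R,3R)-4-[methoxy(methyl)amino]-2,3-dimethyl-4-oxobutyl]-2,6-dimethoxyphenyl N,N-diethylcarbamate | CON(C)C(=O)[C@H](C)[C@H](C)Cc1cc(OC)c(OC(=O)N(CC)CC)c(OC)c1 | intermediate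
11 | 1-(benzyloxy)-4-bromo-2-methoxybenzene | COc1cc(Br)ccc1OCc1ccccc1 | starting material
12 | [4-(benzyloxy)-3-methoxyphenyl]lithium (formed in the flask) | COc1cc([Li])ccc1OCc1ccccc1 | intermediate
13 | 4-[(2R,3R)-4-[4-(benzyloxy)-3-methoxyphenyl]-2,3-dimethyl-4-oxobutyl]-2,6-dimethoxyphenyl N,N-diethylcarbamate | COc1cc(C(=O)[C@H](C)[C@H](C)Cc2cc(OC)c(OC(=O)N(CC)CC)c(OC)c2)ccc1OCc1ccccc1 | intermediate
14 | 4-[(2R,3S)-4-(4-hydroxy-3-methoxyphenyl)-2,3-dimethylbutyl]-2,6-dimethoxyphenyl N,N-diethylcarbamate | COc1cc(C[C@H](C)[C@H](C)Cc2cc(OC)c(OC(=O)N(CC)CC)c(OC)c2)ccc1O | intermediate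
15 | 4-[(2R,3R)-4-(3-methoxy-4-oxocyclohexa-2,5-dien-1-ylidene)-2,3-dimethylbutyl]-2,6-dimethoxyphenyl N,N-diethylcarbamate (p-quinone methide, formed in the flask) | COC1=CC(=C[C@H](C)[C@H](C)Cc2cc(OC)c(OC(=O)N(CC)CC)c(OC)c2)C=CC1=O | intermediate
16 | (6R,7R,8R)-8-(4-hydroxy-3-methoxyphenyl)-1,3-dimethoxy-6,7-dimethyl-5,6,7,8-tetrahydronaphthalen-2-yl N,N-diethylcarbamate | COc1cc([C@@H]2c3c(cc(OC)c(OC(=O)N(CC)CC)c3OC)C[C@@H](C)[C@H]2C)ccc1O | intermediate
17 | (−)-(7'R,8R,8'R)-4,4'-dihydroxy-3,3',5-trimethoxy-2,7'-cyclolignan | COc1cc([C@@H]2c3c(cc(OC)c(O)c3OC)C[C@@H](C)[C@H]2C)ccc1O | target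

Total step count: 9. Longest linear sequence: 8 steps (steps 1 and 3–9).

**Steps most likely to fail**

Step 8 (key step). The oxidant may attack the cyclized product a second time (loss of the C7' hydrogen and dehydrogenation of the new ring), or the quinone methide may tautomerize to the styrene before it is trapped, which would erase C8'. The fallback makes the electrophile at C7' without an oxidant and sets out from ketone 13. NaBH4 in MeOH at 0 °C should give the 7'-carbinol F1 as a mixture of C7' epimers. BF3·OEt2 in CH2Cl2 at −20 °C should ionize both epimers to the same 4-benzyloxybenzyl cation, which closes onto C2 of the carbamate ring in a stereoconvergent Friedel–Crafts alkylation to give the O-benzyl aryltetralin F2. Hydrogenolysis (H2, Pd/C, EtOAc) then removes the benzyl ether, and the sequence comes back to the route at 16.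

Step 3. Discrimination between the two enantiotopic carbonyl groups may be insufficient (or of the wrong sense) with this functionalized arylzinc reagent, or slow transmetalation may let unselective background acylation compete. The fallback sets out from anhydride 2 and moves the asymmetric event to an alkaloid-mediated alcoholysis. Methanol with quinidine or quinine (whichever gives the needed enantiomer) in toluene at −55 °C should give the hemiester F3. Oxalyl chloride with catalytic DMF gives the acid chloride F4, and Pd(PPh3)4-catalysed Negishi acylation with arylzinc 6 gives the keto ester F5. Hydrogenolysis as in step 4 gives the methyl ester F6, and LiOH in THF/water returns to the route at acid 8.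

Step 4. Hydrogenolysis may stall at the γ-lactone because the benzylic C–O bond on this electron-poorer, hindered ring cleaves slowly, or the stronger acid then needed may epimerize C8 before the ketone is reduced. The fallback replaces surface hydrogenolysis by a Mozingo reduction and sets out from keto acid 7. 1,2-Ethanedithiol with BF3·OEt2 in CH2Cl2 should give the dithiolane F7, and Raney nickel in refluxing EtOH should desulfurize it, returning to the route at acid 8.

**Further compounds**

F1 | step 8 | 4-[(2R,3R)-4-[4-(benzyloxy)-3-methoxyphenyl]-4-hydroxy-2,3-dimethylbutyl]-2,6-dimethoxyphenyl N,N-diethylcarbamate (both C4 epimers) | COc1cc(C(O)[C@H](C)[C@H](C)Cc2cc(OC)c(OC(=O)N(CC)CC)c(OC)c2)ccc1OCc1ccccc1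
F2 | step 8 | (6R,7R,8R)-8-[4-(benzyloxy)-3-methoxyphenyl]-1,3-dimethoxy-6,7-dimethyl-5,6,7,8-tetrahydronaphthalen-2-yl N,N-diethylcarbamate | COc1cc([C@@H]2c3c(cc(OC)c(OC(=O)N(CC)CC)c3OC)C[C@@H](C)[C@H]2C)ccc1OCc1ccccc1
F3 | step 3 | (2S,3R)-4-methoxy-2,3-dimethyl-4-oxobutanoic acid | COC(=O)[C@H](C)[C@H](C)C(O)=O
F4 | step 3 | methyl (2R,3S)-4-chloro-2,3-dimethyl-4-oxobutanoate | COC(=O)[C@H](C)[C@H](C)C(Cl)=O
F5 | step 3 | methyl (2R,3S)-4-[4-(diethylcarbamoyloxy)-3,5-dimethoxyphenyl]-2,3-dimethyl-4-oxobutanoate | COC(=O)[C@H](C)[C@H](C)C(=O)c1cc(OC)c(OC(=O)N(CC)CC)c(OC)c1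
F6 | step 3 | methyl (2R,3R)-4-[4-(diethylcarbamoyloxy)-3,5-dimethoxyphenyl]-2,3-dimethylbutanoate | COC(=O)[C@H](C)[C@H](C)Cc1cc(OC)c(OC(=O)N(CC)CC)c(OC)c1
F7 | step 4 | (2R,3S)-3-{2-[4-(diethylcarbamoyloxy)-3,5-dimethoxyphenyl]-1,3-dithiolan-2-yl}-2-methylbutanoic acid | OC(=O)[C@H](C)[C@H](C)C1(SCCS1)c1cc(OC)c(OC(=O)N(CC)CC)c(OC)c1
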